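**Retrosynthetic overview**
1. 19 ⇐ 17: the C2 ketone comes from ester-assisted hydration of the C2≡C3 alkyne, then desilylation.
2. 17 ⇐ 13 + 14: a one-pot mixed-anhydride epoxidation / acyl-transfer lactonisation makes the C6–O lactone bond and the C5–O ester bond (lactone ring formed last).
3. 13 ⇐ 10 + 11: 1,2-alkynylation of the C1 ketone sets C1; C4 comes from the butynol.
4. 10 ⇐ 3: allylic oxidation of the isopropenyl group to the acrylic acid, conjugate borylation/oxidation (C9–O, C10), Saegusa–Ito desaturation (C5=C6).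
5. 3 ⇐ 1: one-carbon ring expansion of (R)-carvone (seven-membered ring formed first).

Assumption: (S)-2-methylbutanoyl chloride (14) is bought as such (otherwise it is made from the commercial (S)-acid and oxalyl chloride).

Naming: from compound 12 on, atoms carry the guaiane locants of the target (ring C1, C5, C6, C7, C8, C9, C10; side chain C2–C4 and C15 on C1; C11–C13 on C7; C14 = methyl on C10). α is the ring face that carries C11 at C7, β the opposite face; the C14 methyl is α and H7 is β throughout.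

**Step 1**
Reactants: 1 (R)-carvone
Product: 3 homocarvone (5S)-2-methyl-5-(prop-1-en-2-yl)cyclohept-2-en-1-one, via α-silyl ketone 2 (not isolated)
Conditions: Me3SiCHN2 (1.3 equiv), Sc(OTf)3 (10 mol %), CH2Cl2, −78 → 0 °C; then 1 M HCl, THF, 23 °C
Reagents that add atoms: (trimethylsilyl)diazomethane, C[Si](C)(C)C=[N+]=[N-]
Why: Lewis-acid-catalysed diazoalkane ring expansion (Tiffeneau–Demjanov type) in which the sp3 carbon C6 of carvone migrates in preference to the alkenyl carbon, so the new carbon is inserted only on the saturated side, acid removes the α-silyl group, and the carvone stereocenter is untouched.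

**Step 2**
Reactants: 3 homocarvone
Product: 4 (5S)-5-(3-hydroxyprop-1-en-2-yl)-2-methylcyclohept-2-en-1-one
Conditions: SeO2 (0.3 equiv), t-BuOOH (2.5 equiv), salicylic acid (0.1 equiv), CH2Cl2, 23 °C
Reagents that add atoms: tert-butyl hydroperoxide, CC(C)(C)OO
Why: Riley allylic oxidation (ene reaction then [2,3]-shift) attacks the electron-rich 1,1-disubstituted isopropenyl alkene at its methyl group, as it does in carvone, and leaves the electron-poor enone alone.

**Step 3**
Reactants: 4 allylic alcohol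
Product: 6 2-[(1S)-4-methyl-5-oxocyclohept-3-en-1-yl]prop-2-enoic acid, via enal 5 (not isolated)
Conditions: TEMPO (10 mol %), NaClO2 (2 equiv), NaOCl (5 mol %), MeCN/phosphate buffer pH 6.7, 35 °C
Reagents that add atoms: sodium chlorite, [Na+].[O-]Cl=O
Why: TEMPO-catalysed oxidation of the primary allylic alcohol to the enal followed in the same pot by Pinnick-type chlorite oxidation to the acid, with NaOCl only catalytic so the alkenes are not chlorinated.

**Step 4**
Reactants: 6 enone acid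
Product: 8 2-[(1S,3R,4S)-3-hydroxy-4-methyl-5-oxocycloheptyl]prop-2-enoic acid, via β-boryl ketone 7 (not isolated)
Conditions: NaOt-Bu (1.2 equiv), CuCl (5 mol %), DPEphos (5 mol %), B2pin2 (1.2 equiv), MeOH (2 equiv), THF, 23 °C; then NaBO3·4H2O, THF/H2O, 23 °C; 1 M HCl work-up
Reagents that add atoms: bis(pinacolato)diboron, CC1(C)OB(OC1(C)C)B1OC(C)(C)C(C)(C)O1; sodium perborate, [Na+].[Na+].O[B-]1(O)OO[B-](O)(O)OO1
Why: Copper-catalysed conjugate borylation (a monovalent copper boryl adds to the enone; the acrylate is inert as its sodium salt) places boron on C9 from the face anti to the C7 side chain as cuprates do with carvone, the epimerisable C10 methyl is expected to settle trans to the C9 substituent, and perborate replaces B by OH with retention.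

**Step 5**
Reactants: 8 hydroxy keto acid
Product: 10 2-[(1R,5S,6R)-6-hydroxy-5-methyl-4-oxocyclohept-2-en-1-yl]prop-2-enoic acid, via silyl enol ether 9 (not isolated)
Conditions: LiN(i-Pr)2 (3.3 equiv), THF, −78 °C; Me3SiCl (3.5 equiv), −78 → 0 °C; then Pd(OAc)2 (10 mol %), O2 (1 atm), DMSO, 23 °C; aqueous citric acid
Reagents that add atoms: chlorotrimethylsilane, C[Si](C)(C)Cl
Why: Kinetic deprotonation at the unhindered methylene next to the ketone (not the methyl-bearing methine) gives the silyl enol ether regioselectively, and Saegusa–Ito oxidation (divalent palladium regenerated by O2) converts it into the enone without touching the three stereocenters.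

**Step 6**
Reactants: 10 hydroxy enone acid; 11 (R)-but-3-yn-2-ol
Product: 13 (4R)-1α,4,9β-tris(trimethylsilyloxy)-4,5-secoguaia-5,11(13)-dien-2-yn-12-oic acid, via triol acid 12 (not isolated)
Conditions: 11 (4 equiv), n-BuLi (8 equiv), THF, −78 °C; add 10, −78 → −30 °C; then Me3SiCl (8 equiv), −78 → 0 °C; pH 7 buffer (cleaves only the silyl ester); used crude
Reagents that add atoms: chlorotrimethylsilane, C[Si](C)(C)Cl
Why: Acetylide 1,2-addition to the enone carbonyl under chelation control, in which the C9 lithium alkoxide binds the C1 carbonyl and the nucleophile enters on the β-face anti to the adjacent C10 α-methyl, sets C1 (OH α, alkynyl β), C4 is carried in from 11, and Me3SiCl then caps the three alkoxides.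

**Step 7**
Reactants: 13 tris-silyl alkene acid; 14 (S)-2-methylbutanoyl chloride
Product: 17 (4R)-5β-[(S)-2-methylbutanoyloxy]-1α,4,9β-tris(trimethylsilyloxy)-4,5-secoguai-11(13)-en-2-yn-12,6α-olide, via mixed anhydride 15 (not isolated), via epoxy anhydride 16 (not isolated)
Conditions: NaH (1.0 equiv), THF, 0 °C; 14 (1.0 equiv), −40 °C; DMDO (1.3 equiv, acetone), −40 → −10 °C; then solvent switch to CH2Cl2, Sc(OTf)3 (5 mol %), −40 → 0 °C
Reagents that add atoms: dimethyldioxirane, CC1(C)OO1
Why: Proposed new method: oxidative acyloxylactonisation of a mixed anhydride, in which DMDO epoxidises C5=C6 on the β-face (anti to the 1α-silyloxy group and the 7α side chain), the Lewis acid lets the acrylic C=O of the anhydride open the epoxide 5-exo at C6 with inversion (cis-lactone, C6–O α), and the resulting O-acyl lactonium ion hands its (S)-2-methylbutanoyl group to the C5 β-alkoxide freed in the same event, so the epoxide oxygen becomes the ester oxygen and no other hydroxyl is acylated; the closest known reactions are the acid-triggered lactonisation of γ,δ-epoxy acids and the Lewis-acid ring-opening of epoxides by carboxylic anhydrides to vicinal diesters.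

**Step 8**
Reactants: 17 acyloxy lactone
Product: 19 target (4R)-1α,4,9β-trihydroxy-5β-[(S)-2-methylbutanoyloxy]-2-oxo-4,5-secoguai-11(13)-en-12,6α-olide, via silylated ketone 18 (not isolated)
Conditions: Ph3PAuNTf2 (5 mol %), H2O (5 equiv), 1,4-dioxane, 23 °C; then citric acid, MeOH/H2O, 23 °C
Reagents that add atoms: water, O
Why: Gold-catalysed alkyne hydration with anchimeric assistance, in which the C5 ester carbonyl (cis to the alkyne) attacks the triple bond activated by monovalent gold 6-exo at C2 so that oxygen ends on C2 and not C3, after which mild acid removes the three silyl groups without touching any stereocenter.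

**Compound list**
1 | (R)-carvone, (5R)-2-methyl-5-(prop-1-en-2-yl)cyclohex-2-en-1-one | CC1=CC[C@H](CC1=O)C(C)=C | starting material
2 | α-silyl ketone: 3 carrying Me3Si on the inserted carbon next to the ketone (both epimers) | C1[C@H](C(C)=C)CC=C(C)C(=O)C1[Si](C)(C)C | intermediate
3 | homocarvone, (5S)-2-methyl-5-(prop-1-en-2-yl)cyclohept-2-en-1-one | C1[C@H](C(C)=C)CC=C(C)C(=O)C1 | intermediate
4 | (5S)-5-(3-hydroxyprop-1-en-2-yl)-2-methylcyclohept-2-en-1-one | C1[C@H](C(CO)=C)CC=C(C)C(=O)C1 | intermediate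
5 | enal, 2-[(1S)-4-methyl-5-oxocyclohept-3-en-1-yl]prop-2-enal | C1[C@H](C(C=O)=C)CC=C(C)C(=O)C1 | intermediate
6 | 2-[(1S)-4-methyl-5-oxocyclohept-3-en-1-yl]prop-2-enoic acid | C1[C@H](C(C(=O)O)=C)CC=C(C)C(=O)C1 | intermediate
7 | β-boryl ketone: 8 with pinacolboryl in place of the hydroxyl (same configuration) | C1[C@H](C(C(=O)O)=C)C[C@@H](B2OC(C)(C)C(C)(C)O2)[C@H](C)C(=O)C1 | intermediate
8 | 2-[(1S,3R,4S)-3-hydroxy-4-methyl-5-oxocycloheptyl]prop-2-enoic acid | C1[C@H](C(C(=O)O)=C)C[C@@H](O)[C@H](C)C(=O)C1 | intermediate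
9 | silyl enol ether: tris(trimethylsilyl) derivative of 8 (silyl ether, silyl ester, silyl enol ether toward the methylene) | C1[C@H](C(C(=O)O[Si](C)(C)C)=C)C[C@@H](O[Si](C)(C)C)[C@H](C)C(O[Si](C)(C)C)=C1 | intermediate
10 | 2-[(1R,5S,6R)-6-hydroxy-5-methyl-4-oxocyclohept-2-en-1-yl]prop-2-enoic acid | C1[C@H](C(C(=O)O)=C)C[C@@H](O)[C@H](C)C(=O)C=1 | intermediate
11 | (R)-but-3-yn-2-ol | C#C[C@@H](C)O | starting material
12 | triol acid, (4R)-1α,4,9β-trihydroxy-4,5-secoguaia-5,11(13)-dien-2-yn-12-oic acid | C1[C@H](C(C(=O)O)=C)C[C@@H](O)[C@H](C)[C@@](O)(C#C[C@@H](C)O)C=1 | intermediate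
13 | (4R)-1α,4,9β-tris(trimethylsilyloxy)-4,5-secoguaia-5,11(13)-dien-2-yn-12-oic acid | C1[C@H](C(C(=O)O)=C)C[C@@H](O[Si](C)(C)C)[C@H](C)[C@@](O[Si](C)(C)C)(C#C[C@@H](C)O[Si](C)(C)C)C=1 | intermediate
14 | (S)-2-methylbutanoyl chloride | ClC(=O)[C@@H](C)CC | starting material
15 | mixed anhydride of 13 and (S)-2-methylbutanoic acid | C1[C@H](C(C(=O)OC(=O)[C@@H](C)CC)=C)C[C@@H](O[Si](C)(C)C)[C@H](C)[C@@](O[Si](C)(C)C)(C#C[C@@H](C)O[Si](C)(C)C)C=1 | intermediate
16 | epoxy anhydride, 5β,6β-epoxide of 15 | O1[C@H]2[C@H](C(C(=O)OC(=O)[C@@H](C)CC)=C)C[C@@H](O[Si](C)(C)C)[C@H](C)[C@@](O[Si](C)(C)C)(C#C[C@@H](C)O[Si](C)(C)C)[C@@H]12 | intermediate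
17 | (4R)-5β-[(S)-2-methylbutanoyloxy]-1α,4,9β-tris(trimethylsilyloxy)-4,5-secoguai-11(13)-en-2-yn-12,6α-olide | C=C1C(=O)O[C@@H]2[C@H]1C[C@@H](O[Si](C)(C)C)[C@H](C)[C@@](O[Si](C)(C)C)(C#C[C@@H](C)O[Si](C)(C)C)[C@H]2OC(=O)[C@@H](C)CC | intermediate
18 | silylated ketone, 1,4,9-tris(trimethylsilyl) ether of 19 | C=C1C(=O)O[C@@H]2[C@H]1C[C@@H](O[Si](C)(C)C)[C@H](C)[C@@](O[Si](C)(C)C)(C(=O)C[C@@H](C)O[Si](C)(C)C)[C@H]2OC(=O)[C@@H](C)CC | intermediate
19 | CNP0291806.4, (1S,5S,6R,7S,9R,10S,4R)-1α,4,9β-trihydroxy-5β-[(S)-2-methylbutanoyloxy]-2-oxo-4,5-secoguai-11(13)-en-12,6α-olide | C=C1C(=O)O[C@@H]2[C@H]1C[C@@H](O)[C@H](C)[C@@](O)(C(=O)C[C@@H](C)O)[C@H]2OC(=O)[C@@H](C)CC | target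

**Step count**
Total steps: 8. Longest linear sequence: 8 steps (1 → 19); 11 and 14 are bought.

**Steps most likely to fail**

Step 7 (the new cascade). The mixed anhydride may scramble, the Lewis acid may trigger a semipinacol shift of the 1-silyloxy epoxide, or acyl transfer may be incomplete. The fallback uses known chemistry, sets out from 13 and comes back at 17. Buffered m-CPBA (NaHCO3, CH2Cl2, 0 °C; Prilezhaev epoxidation on the β-face) gives the 5β,6β-epoxy acid F1, which closes by itself (5-exo, inversion at C6) to the 5β-hydroxy lactone F2. Its C5 hydroxyl is the only free one and is esterified with 14 (pyridine, DMAP, CH2Cl2, 0 °C) to give 17.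

Step 6 (C1 configuration). Facial selectivity on a flexible cycloheptenone may be low. The fallback makes the configuration of the adduct irrelevant and sets C1 by C–O bond formation; it sets out from 13, used together with the C1 epimer of 13 F3, and comes back at 19.
- Catalytic Me3SiOTf (CH2Cl2, −78 °C) ionises the tertiary propargylic, allylic silyl ether, and the tethered acid closes on C6 with allylic transposition to give the enyne cis-lactone F4.
- DMDO epoxidises the C1=C5 alkene on the convex β-face to give the 1β,5β-epoxide F5.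
- (S)-2-Methylbutanoic acid (toluene, 40 °C) opens it at the tertiary propargylic C1 with inversion to give the 1α-acyloxy 5β-alcohol F6.
- Et3N/DMAP moves the acyl group to the secondary oxygen to give the 5β-ester 1α-alcohol F7.
- F7, under the step 8 conditions, passes through the bis-silyl ketone F8 to 19.

Step 4 (C9 face and C10 epimer ratio). The methyl-bearing centre is set by protonation and may come out cis to the C9 oxygen. The fallback sets out from 6 and comes back at 8. Weitz–Scheffer epoxidation (H2O2, NaOH, MeOH, 0 °C; attack anti to the C7 side chain) gives the 9β,10β-epoxy keto acid F9. SmI2 (2.2 equiv, THF/MeOH, −90 °C) cleaves the C10–O bond, and the trivalent samarium enolate, chelated to the C9 alkoxide, is protonated from the β-face to give 8.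

**Further compounds**
F1 | step 7 | 5β,6β-epoxide of 13 (epoxy acid) | O1[C@H]2[C@H](C(C(=O)O)=C)C[C@@H](O[Si](C)(C)C)[C@H](C)[C@@](O[Si](C)(C)C)(C#C[C@@H](C)O[Si](C)(C)C)[C@@H]12
F2 | step 7 | (4R)-5β-hydroxy-1α,4,9β-tris(trimethylsilyloxy)-4,5-secoguai-11(13)-en-2-yn-12,6α-olide | C=C1C(=O)O[C@@H]2[C@H]1C[C@@H](O[Si](C)(C)C)[C@H](C)[C@@](O[Si](C)(C)C)(C#C[C@@H](C)O[Si](C)(C)C)[C@H]2O
F3 | step 6 | C1 epimer of 13 (1β-silyloxy, alkynyl α) | C1[C@H](C(C(=O)O)=C)C[C@@H](O[Si](C)(C)C)[C@H](C)[C@](O[Si](C)(C)C)(C#C[C@@H](C)O[Si](C)(C)C)C=1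
F4 | step 6 | (4R)-4,9β-bis(trimethylsilyloxy)-4,5-secoguaia-1(5),11(13)-dien-2-yn-12,6α-olide | C=C1C(=O)O[C@@H]2[C@H]1C[C@@H](O[Si](C)(C)C)[C@H](C)C(C#C[C@@H](C)O[Si](C)(C)C)=C2
F5 | step 6 | 1β,5β-epoxide of F4 | C=C1C(=O)O[C@@H]2[C@H]1C[C@@H](O[Si](C)(C)C)[C@H](C)[C@@]3(C#C[C@@H](C)O[Si](C)(C)C)O[C@@H]23
F6 | step 6 | (4R)-5β-hydroxy-1α-[(S)-2-methylbutanoyloxy]-4,9β-bis(trimethylsilyloxy)-4,5-secoguai-11(13)-en-2-yn-12,6α-olide | C=C1C(=O)O[C@@H]2[C@H]1C[C@@H](O[Si](C)(C)C)[C@H](C)[C@@](OC(=O)[C@@H](C)CC)(C#C[C@@H](C)O[Si](C)(C)C)[C@H]2O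
F7 | step 6 | (4R)-1α-hydroxy-5β-[(S)-2-methylbutanoyloxy]-4,9β-bis(trimethylsilyloxy)-4,5-secoguai-11(13)-en-2-yn-12,6α-olide | C=C1C(=O)O[C@@H]2[C@H]1C[C@@H](O[Si](C)(C)C)[C@H](C)[C@@](O)(C#C[C@@H](C)O[Si](C)(C)C)[C@H]2OC(=O)[C@@H](C)CC
F8 | step 6 | 4,9-bis(trimethylsilyl) ether of 19 | C=C1C(=O)O[C@@H]2[C@H]1C[C@@H](O[Si](C)(C)C)[C@H](C)[C@@](O)(C(=O)C[C@@H](C)O[Si](C)(C)C)[C@H]2OC(=O)[C@@H](C)CC
F9 | step 4 | 9β,10β-epoxide of 6 (epoxy keto acid) | C1[C@H](C(C(=O)O)=C)C[C@H]2O[C@@]2(C)C(=O)C1
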